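**Retrosynthetic overview**
- Target ⇒ open the nitrogen ring at C1–C8a (Bischler–Napieralski) ⇒ demethylate C4'–OMe to the naphthol ⇒ open ring B at C2'–C3' (aldol) to a 2-acetylaryl ketone ⇒ cut at the aryne insertion to an aryl-substituted acetylacetone plus 3-methoxybenzyne. Forward, these four events run in one flask, so ring B and the nitrogen ring both close in the last operation and no biaryl cross-coupling is needed.
- Aryl-substituted acetylacetone ⇒ N-acetyl (S)-arylpropan-2-amine plus acetylacetone (oxidative C–H/C–H coupling).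
- N-acetyl amine ⇒ 1-bromo-3,5-dimethoxybenzene plus the cyclic sulfamidate of Boc-L-alaninol (C3 is bought as S).
- Ring order: the dimethoxybenzene ring and naphthalene ring A are bought. Ring B forms first, then the nitrogen ring. The biaryl axis appears when ring B aromatises.

Assumption: the SMILES fixes only C3 (S) and leaves the C5–C1' biaryl axis open, so the 3S compound is made and the two atropisomers, which form together, are separated by chromatography if one is wanted.

**Route**

Step 1
Reactants: 1 1-bromo-3,5-dimethoxybenzene; 2 tert-butyl (4S)-4-methyl-1,2,3-oxathiazolidine-3-carboxylate 2,2-dioxide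
Product: 5 tert-butyl N-[(2S)-1-(3,5-dimethoxyphenyl)propan-2-yl]carbamate, via 3,5-dimethoxyphenyllithium 3 (not isolated), via lithium N-Boc-sulfamate 4 (not isolated)
Conditions: n-BuLi (1.05 equiv), THF, −78 °C; then 2, −78 to 0 °C; then 20% aq. citric acid, rt
Reagents that add atoms: none
Why: Bromine–lithium exchange gives aryllithium 3, which opens the cyclic sulfamidate by SN2 attack at the primary O–CH2 carbon (nucleophilic ring-opening of a cyclic sulfamidate), so the C–N stereocentre from L-alaninol is not touched and stays S, and mild aqueous acid hydrolyses N-sulfamate 4 while leaving the Boc group.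

Step 2
Reactants: 5 tert-butyl N-[(2S)-1-(3,5-dimethoxyphenyl)propan-2-yl]carbamate
Product: 7 N-[(2S)-1-(3,5-dimethoxyphenyl)propan-2-yl]acetamide, via amine hydrochloride 6 (not isolated)
Conditions: HCl (4 M in dioxane), rt; then Ac2O, Et3N, CH2Cl2, 0 °C to rt
Reagents that add atoms: acetic anhydride CC(=O)OC(C)=O
Why: Acidolysis of the Boc carbamate followed by N-acylation of the amine salt (amide formation) gives the Bischler–Napieralski substrate without breaking any bond to the stereocentre.

Step 3
Reactants: 7 N-[(2S)-1-(3,5-dimethoxyphenyl)propan-2-yl]acetamide; 8 pentane-2,4-dione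
Product: 9 N-[(2S)-1-[2-(2,4-dioxopentan-3-yl)-3,5-dimethoxyphenyl]propan-2-yl]acetamide
Conditions: PhI(OCOCF3)2 (1.2 equiv), 8 (3 equiv), (CF3)2CHOH, 0 °C to rt
Reagents that add atoms: none
Why: Kita-type oxidative nucleophilic aromatic substitution, in which PhI(OCOCF3)2 in (CF3)2CHOH oxidises the electron-rich dimethoxyarene to its radical cation, the enol of 8 adds at the position para to one OMe and ortho to the other (C2 and C6 are identical by symmetry) and rearomatisation gives the C-arylated diketone; no stereocentre is involved.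

Step 4
Reactants: 9 N-[(2S)-1-[2-(2,4-dioxopentan-3-yl)-3,5-dimethoxyphenyl]propan-2-yl]acetamide; 10 3-methoxy-2-(trimethylsilyl)phenyl trifluoromethanesulfonate
Product: 15 (3S)-5-(4,5-dimethoxy-2-methylnaphthalen-1-yl)-6,8-dimethoxy-1,3-dimethyl-3,4-dihydroisoquinoline (O-methylancistrocladinine), via 3-methoxybenzyne 11 (not isolated), via triketone amide 12 (not isolated), via naphthol amide 13 (not isolated), via methyl ether amide 14 (not isolated)
Conditions: 10 (1.3 equiv), CsF (4 equiv), MeCN, 80 °C; then MeI, 40 °C; then POCl3 (10 equiv), 80 °C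
Reagents that add atoms: iodomethane CI
Why: Proposed new method: the cesium enolate of 9 adds to aryne 11 at the carbon remote from OMe, the aryl anion attacks one acetyl group and the benzocyclobutenoxide fragments to 12 (aryne acyl-alkylation, i.e. insertion into the C–C(O) bond of a 1,3-diketone), the aryl methyl ketone enolate of 12 closes ring B by intramolecular aldol condensation and aromatisation to the naphthoxide of 13 (as 2-acetonylacetophenones give 1-naphthols under base), MeI gives 14 (Williamson ether synthesis), and POCl3 closes the nitrogen ring by Bischler–Napieralski cyclisation at the only free position ortho to the side chain, which is activated by one ortho and one para OMe; the closest known reactions are these four run separately, the S centre is carried through untouched and the biaryl axis forms unselectively.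

**Compound list**
1 | 1-bromo-3,5-dimethoxybenzene | COc1cc(Br)cc(OC)c1 | starting material
2 | tert-butyl (4S)-4-methyl-1,2,3-oxathiazolidine-3-carboxylate 2,2-dioxide | C[C@H]1COS(=O)(=O)N1C(=O)OC(C)(C)C | starting material
3 | 3,5-dimethoxyphenyllithium | [Li]c1cc(OC)cc(OC)c1 | intermediate
4 | lithium N-(tert-butoxycarbonyl)-N-[(2S)-1-(3,5-dimethoxyphenyl)propan-2-yl]sulfamate | COc1cc(C[C@H](C)N(C(=O)OC(C)(C)C)S(=O)(=O)[O-])cc(OC)c1.[Li+] | intermediate
5 | tert-butyl N-[(2S)-1-(3,5-dimethoxyphenyl)propan-2-yl]carbamate | COc1cc(C[C@H](C)NC(=O)OC(C)(C)C)cc(OC)c1 | intermediate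
6 | (2S)-1-(3,5-dimethoxyphenyl)propan-2-aminium chloride | COc1cc(C[C@H](C)[NH3+])cc(OC)c1.[Cl-] | intermediate
7 | N-[(2S)-1-(3,5-dimethoxyphenyl)propan-2-yl]acetamide | COc1cc(C[C@H](C)NC(C)=O)cc(OC)c1 | intermediate
8 | pentane-2,4-dione (acetylacetone) | CC(=O)CC(C)=O | starting material
9 | N-[(2S)-1-[2-(2,4-dioxopentan-3-yl)-3,5-dimethoxyphenyl]propan-2-yl]acetamide | COc1cc(OC)c(C(C(C)=O)C(C)=O)c(C[C@H](C)NC(C)=O)c1 | intermediate
10 | 3-methoxy-2-(trimethylsilyl)phenyl trifluoromethanesulfonate | COc1cccc(OS(=O)(=O)C(F)(F)F)c1[Si](C)(C)C | starting material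
11 | 3-methoxybenzyne (aryne bond between the two carbons that carried OTf and SiMe3) | COC1=CC=CC#C1 | intermediate
12 | N-[(2S)-1-[2-[1-(2-acetyl-3-methoxyphenyl)-2-oxopropyl]-3,5-dimethoxyphenyl]propan-2-yl]acetamide (the new CH centre is unassigned and is lost on aromatisation) | COc1cccc(C(C(C)=O)c2c(OC)cc(OC)cc2C[C@H](C)NC(C)=O)c1C(C)=O | intermediate
13 | N-[(2S)-1-[2-(4-hydroxy-5-methoxy-2-methylnaphthalen-1-yl)-3,5-dimethoxyphenyl]propan-2-yl]acetamide (present in the flask as its cesium salt) | COc1cccc2c(-c3c(OC)cc(OC)cc3C[C@H](C)NC(C)=O)c(C)cc(O)c12 | intermediate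
14 | N-[(2S)-1-[2-(4,5-dimethoxy-2-methylnaphthalen-1-yl)-3,5-dimethoxyphenyl]propan-2-yl]acetamide | COc1cccc2c(-c3c(OC)cc(OC)cc3C[C@H](C)NC(C)=O)c(C)cc(OC)c12 | intermediate
15 | (3S)-5-(4,5-dimethoxy-2-methylnaphthalen-1-yl)-6,8-dimethoxy-1,3-dimethyl-3,4-dihydroisoquinoline (O-methylancistrocladinine) | COc1cc(OC)c(-c2c(C)cc(OC)c3c(OC)cccc23)c2c1C(C)=N[C@@H](C)C2 | target

**Step count and risks**

Total step count: 4. Longest linear sequence: 4 steps (1 → 5 → 7 → 9 → 15).

Step 4 is the most likely to fail. The enolate of 9 is hindered and may attack the aryne through oxygen, or the amide N–H may be arylated. The aldol may also close the other way to a 2-naphthol, and fluoride salts and water left in the flask consume POCl3. The fallback sets out from 9 and comes back at 12, replacing aryne insertion by a palladium-catalysed ketone arylation. 9 is deacetylated (K2CO3, MeOH, 60 °C, retro-Claisen) to N-[(2S)-1-[3,5-dimethoxy-2-(2-oxopropyl)phenyl]propan-2-yl]acetamide F1. F1 is arylated at its benzylic ketone carbon with commercial 1-(2-bromo-6-methoxyphenyl)ethanone (Pd(OAc)2, XPhos, K3PO4, toluene, 100 °C) to give 12. Under the basic conditions 12 closes to 13, which is now isolated, methylated (MeI, K2CO3, acetone) to 14 and cyclised with POCl3 in MeCN to 15, each in its own flask.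

Step 3 is the second risk. The enol may add at C4 between the two OMe groups, the product 9 may be oxidised further, and the oxidant may consume 8. The fallback sets out from 7 and comes back at 9, replacing the radical-cation coupling by an aryl-lead ligand coupling. 7 is plumbated with Pb(OAc)4 (CHCl3, dichloroacetic acid, rt) at the same ring position to give {2-[(2S)-2-acetamidopropyl]-4,6-dimethoxyphenyl}lead triacetate F2. F2 then arylates 8 (pyridine, CHCl3, 40 °C, Pinhey arylation) to give 9.

Step 1 is the third risk. The aryllithium may attack the Boc carbonyl or sulfur instead of the CH2 carbon, and the hydrolysis may remove some Boc. The fallback sets out from 1 and comes back at 7, replacing the sulfamidate by an epoxide and a later nitrogen displacement. Aryllithium 3, made from 1 as before, opens (R)-2-methyloxirane at its CH2 end (BF3·OEt2, THF, −78 °C) to give (2R)-1-(3,5-dimethoxyphenyl)propan-2-ol F3. Mitsunobu displacement ((PhO)2P(O)N3, DIAD, PPh3, THF, 0 °C) inverts the carbinol carbon and gives 1-[(2S)-2-azidopropyl]-3,5-dimethoxybenzene F4. Staudinger reduction (PPh3, THF/H2O, 50 °C) gives (2S)-1-(3,5-dimethoxyphenyl)propan-2-amine F5, which is acetylated (Ac2O, Et3N, CH2Cl2) to 7.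

**Further compounds**
F1 | step 4 | N-[(2S)-1-[3,5-dimethoxy-2-(2-oxopropyl)phenyl]propan-2-yl]acetamide | COc1cc(OC)c(CC(C)=O)c(C[C@H](C)NC(C)=O)c1
F2 | step 3 | {2-[(2S)-2-acetamidopropyl]-4,6-dimethoxyphenyl}lead triacetate | COc1cc(OC)c([Pb](OC(C)=O)(OC(C)=O)OC(C)=O)c(C[C@H](C)NC(C)=O)c1
F3 | step 1 | (2R)-1-(3,5-dimethoxyphenyl)propan-2-ol | COc1cc(C[C@@H](C)O)cc(OC)c1
F4 | step 1 | 1-[(2S)-2-azidopropyl]-3,5-dimethoxybenzene | COc1cc(C[C@H](C)N=[N+]=[N-])cc(OC)c1
F5 | step 1 | (2S)-1-(3,5-dimethoxyphenyl)propan-2-amine | COc1cc(C[C@H](C)N)cc(OC)c1
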